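**Retrosynthetic overview**
1. The target comes from the (2S)-flavan-5,7-diol by double O-methylation.
2. Key disconnection: both chroman rings are opened at once. Ring A is cut at C4a–C5 and C6–C7 (two Claisen-type C–C bonds) and ring C at O1–C8a (oxa-Michael). This leads to an acyclic (S)-7-aryl-7-hydroxyhept-2-ynoate and methyl 5-methylhex-4-enoate, which brings C5, C6 and the prenyl group, so the prenyl position is fixed by construction.
3. The hydroxy ynoate comes from carboxylation of (S)-1-(4-methoxyphenyl)hex-5-yn-1-ol, made by asymmetric transfer hydrogenation (sets C2) of the Friedel–Crafts ketone from anisole and hex-5-ynoic acid.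
4. The ester comes from a Johnson–Claisen rearrangement of 2-methylbut-3-en-2-ol.
5. Ring order: ring B is bought (anisole); ring C and then ring A are formed in the same flask in the key step.

Assumption: the stereodescriptor in the SMILES corresponds to the (2S)-flavan (O1 > aryl > C3 > H), and hex-5-ynoic acid is taken as an inexpensive catalogue compound.

**Route**

Step 1
Reactants: 1 anisole; 2 hex-5-ynoic acid
Product: 4 1-(4-methoxyphenyl)hex-5-yn-1-one, via hex-5-ynoyl chloride 3 (not isolated)
Conditions: (COCl)2, DMF (cat.), CH2Cl2, 0 → 25 °C; then 1, AlCl3 (1.2 equiv), CH2Cl2, −10 → 0 °C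
Reagents that add atoms: none
Why: Friedel–Crafts acylation, in which the acylium ion from 3 attacks anisole para to the methoxy group and the deactivated aryl ketone does not react again; no stereocentre is formed.

Step 2
Reactants: 4 1-(4-methoxyphenyl)hex-5-yn-1-one
Product: 5 (1S)-1-(4-methoxyphenyl)hex-5-yn-1-ol
Conditions: RuCl[(S,S)-TsDPEN](p-cymene) (1 mol%), HCO2H/Et3N (5:2), 30 °C
Reagents that add atoms: none
Why: Noyori asymmetric transfer hydrogenation, in which the (S,S)-TsDPEN ruthenium hydride reduces aryl alkyl ketones through a six-membered CH–π-controlled transition state to the (S)-carbinol (typically ≥95% ee for 4-methoxyaryl ketones), which sets C2 of the target while the isolated alkyne is left alone.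

Step 3
Reactants: 5 (1S)-1-(4-methoxyphenyl)hex-5-yn-1-ol
Product: 7 methyl (7S)-7-hydroxy-7-(4-methoxyphenyl)hept-2-ynoate, via hydroxy ynoic acid 6 (not isolated)
Conditions: n-BuLi (2.2 equiv), THF, −78 °C; CO2; cold 1 M HCl; then MeI, KHCO3, DMF, 25 °C
Reagents that add atoms: carbon dioxide, O=C=O; iodomethane, CI
Why: Carboxylation of the lithium acetylide followed by SN2 O-alkylation of the carboxylate; the alkoxide only forms a carbonate that falls apart on acidification, bicarbonate is too weak to start conjugate addition of the free hydroxyl to the ynoate, and the C–O bond of the stereocentre is never broken.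

Step 4
Reactants: 8 2-methylbut-3-en-2-ol; 9 trimethyl orthoacetate
Product: 11 methyl 5-methylhex-4-enoate, via mixed ketene acetal 10 (not isolated)
Conditions: EtCO2H (cat.), neat, 110 → 140 °C, MeOH distilled off
Reagents that add atoms: none
Why: Johnson–Claisen rearrangement, in which acid-catalysed exchange and loss of methanol give ketene acetal 10 and its chair-like [3,3]-sigmatropic shift delivers the γ,δ-unsaturated ester with the trisubstituted (prenyl-type) alkene; no stereocentre is formed.

Step 5
Reactants: 7 methyl (7S)-7-hydroxy-7-(4-methoxyphenyl)hept-2-ynoate; 11 methyl 5-methylhex-4-enoate (1.3 equiv)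
Product: 14 (2S)-2-(4-methoxyphenyl)-6-(3-methylbut-2-en-1-yl)-3,4-dihydro-2H-chromene-5,7-diol, via oxanylidene acetate 12 (not isolated), via acylated keto ester 13 (not isolated)
Conditions: KOt-Bu (10 mol%), THF, 0 °C; LiN(i-Pr)2 (1.1 equiv), −78 °C; 11, −78 → 25 °C; LiN(i-Pr)2 (2.2 equiv), −78 → 40 °C; AcOH
Reagents that add atoms: none
Why: Proposed new method: an anionic [4+2] benzannulation in which (i) the alkoxide of 7 closes ring C by 6-exo-dig oxa-Michael addition to the ynoate (known for δ-hydroxy ynoates) to give vinylogous carbonate 12, (ii) γ-deprotonation of 12 gives a dienolate that is acylated at the ring γ-carbon by ester 11 (vinylogous Claisen condensation, as in γ-acylation of 3-alkoxycrotonate dienolates) to give 13, and (iii) a second deprotonation at the CH2 next to the ketone of 13 triggers a Dieckmann-type Claisen cyclisation onto the cis-disposed ester (closest known types: biomimetic Claisen aromatisation of 3-alkoxy-5-oxo-enoates to phloroglucinol monoethers, and naphthalene-1,3-diol formation from ortho-acetonyl benzoates), after which loss of methoxide and tautomerisation give aromatic ring A with the prenyl group locked between the two hydroxyls; the C2 stereocentre is a spectator because neither its C–O nor its C–H bond is touched under base.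

Step 6
Reactants: 14 (2S)-2-(4-methoxyphenyl)-6-(3-methylbut-2-en-1-yl)-3,4-dihydro-2H-chromene-5,7-diol
Product: 15 (2S)-5,7-dimethoxy-2-(4-methoxyphenyl)-6-(3-methylbut-2-en-1-yl)-3,4-dihydro-2H-chromene (target)
Conditions: MeI (3 equiv), K2CO3, acetone, 56 °C
Reagents that add atoms: iodomethane, CI
Why: Williamson ether synthesis (SN2 of both phenoxides on MeI) under weak-base aprotic conditions that favour O- over C-methylation of the phloroglucinol-type ring; the benzylic ether stereocentre is stable to K2CO3.

**Compound list**
1 | anisole | COc1ccccc1 | starting material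
2 | hex-5-ynoic acid | C#CCCCC(=O)O | starting material
3 | hex-5-ynoyl chloride (not isolated) | C#CCCCC(=O)Cl | intermediate
4 | 1-(4-methoxyphenyl)hex-5-yn-1-one | COc1ccc(cc1)C(=O)CCCC#C | intermediate
5 | (1S)-1-(4-methoxyphenyl)hex-5-yn-1-ol | COc1ccc([C@@H](O)CCCC#C)cc1 | intermediate
6 | (7S)-7-hydroxy-7-(4-methoxyphenyl)hept-2-ynoic acid (not isolated) | COc1ccc([C@@H](O)CCCC#CC(=O)O)cc1 | intermediate
7 | methyl (7S)-7-hydroxy-7-(4-methoxyphenyl)hept-2-ynoate | COc1ccc([C@@H](O)CCCC#CC(=O)OC)cc1 | intermediate
8 | 2-methylbut-3-en-2-ol | CC(C)(O)C=C | starting material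
9 | trimethyl orthoacetate (1,1,1-trimethoxyethane) | CC(OC)(OC)OC | starting material
10 | 2-[(1-methoxyethenyl)oxy]-2-methylbut-3-ene (not isolated) | COC(=C)OC(C)(C)C=C | intermediate
11 | methyl 5-methylhex-4-enoate | COC(=O)CCC=C(C)C | intermediate
12 | methyl (2E)-2-[(6S)-6-(4-methoxyphenyl)oxan-2-ylidene]acetate (not isolated; deprotonated in the flask to its lithium dienolate) | COC(=O)/C=C1\CCC[C@@H](c2ccc(OC)cc2)O1 | intermediate
13 | methyl (2E)-2-[(6S)-6-(4-methoxyphenyl)-3-(5-methylhex-4-enoyl)oxan-2-ylidene]acetate (not isolated; C3 epimers, present as lithium enolate) | COC(=O)/C=C1\C(C(=O)CCC=C(C)C)CC[C@@H](c2ccc(OC)cc2)O1 | intermediate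
14 | (2S)-2-(4-methoxyphenyl)-6-(3-methylbut-2-en-1-yl)-3,4-dihydro-2H-chromene-5,7-diol | COc1ccc([C@@H]2CCc3c(cc(O)c(CC=C(C)C)c3O)O2)cc1 | intermediate
15 | (2S)-5,7-dimethoxy-2-(4-methoxyphenyl)-6-(3-methylbut-2-en-1-yl)-3,4-dihydro-2H-chromene | COc1ccc([C@@H]2CCc3c(cc(OC)c(CC=C(C)C)c3OC)O2)cc1 | target

**Totals and risks**
Total step count: 6. Longest linear sequence: 5 steps (steps 1, 2, 3, 5 and 6; step 4 is the side branch).

Most likely to fail, in order:

Step 5 (one-pot ring C / ring A cascade). The enolisable ester 11 may be deprotonated instead of acylating the dienolate of 12, and the enolate of 13 may O-acylate to a fused 2-pyranone instead of closing ring A. The fallback sets out from 7 and comes back at 14; it closes the two rings in separate flasks and closes ring A under electrophilic instead of anionic activation. Compound 7 is cyclised with KOt-Bu (10 mol%) and 12 is isolated. The dienolate of 12 (LiN(i-Pr)2, −78 °C) is acylated with 11 and 13 is isolated after a cold quench. LiOH hydrolyses the ester to (2E)-2-[(6S)-6-(4-methoxyphenyl)-3-(5-methylhex-4-enoyl)oxan-2-ylidene]acetic acid F1. Ac2O/NaOAc at 110 °C converts it through the mixed anhydride into a dienylketene, whose 6π-electrocyclisation (the ring-closing event of cyclobutenone-based benzannulations and of the classical naphthol synthesis from Stobbe half-esters) gives, after acetylation, (2S)-2-(4-methoxyphenyl)-6-(3-methylbut-2-en-1-yl)-3,4-dihydro-2H-chromene-5,7-diyl diacetate F2. K2CO3/MeOH then removes both acetates to give 14.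

Step 3 (carboxylation and esterification with a free hydroxyl). Dianion carboxylation may be incomplete, and the hydroxy ynoate may undergo conjugate addition early. The fallback sets out from 5 and comes back at 7 and uses a protecting group and a chloroformate instead of CO2. TBSCl/imidazole gives tert-butyl{[(1S)-1-(4-methoxyphenyl)hex-5-yn-1-yl]oxy}dimethylsilane F3. n-BuLi and then ClCO2Me give methyl (7S)-7-{[tert-butyl(dimethyl)silyl]oxy}-7-(4-methoxyphenyl)hept-2-ynoate F4. HF·pyridine, which is not basic and so cannot start the oxa-Michael addition, removes the silyl group to give 7.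

Step 1 (Friedel–Crafts acylation beside a terminal alkyne). The acylium ion can cyclise onto its own alkyne, or HCl/AlCl3 can add to the triple bond. The fallback sets out from 2 and comes back at 4 and reverses the polarity of the ketone synthesis. Acid 2 is converted with 1,1'-carbonyldiimidazole and MeNHOMe·HCl into N-methoxy-N-methylhex-5-ynamide F5. 4-MeOC6H4MgBr (2.2 equiv, the first equivalent being spent on the alkyne C–H) then adds once to give 4 after work-up.

**Further compounds**
F1 | step 5 | (2E)-2-[(6S)-6-(4-methoxyphenyl)-3-(5-methylhex-4-enoyl)oxan-2-ylidene]acetic acid | OC(=O)/C=C1\C(C(=O)CCC=C(C)C)CC[C@@H](c2ccc(OC)cc2)O1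
F2 | step 5 | (2S)-2-(4-methoxyphenyl)-6-(3-methylbut-2-en-1-yl)-3,4-dihydro-2H-chromene-5,7-diyl diacetate | COc1ccc([C@@H]2CCc3c(cc(OC(C)=O)c(CC=C(C)C)c3OC(C)=O)O2)cc1
F3 | step 3 | tert-butyl{[(1S)-1-(4-methoxyphenyl)hex-5-yn-1-yl]oxy}dimethylsilane | COc1ccc([C@@H](O[Si](C)(C)C(C)(C)C)CCCC#C)cc1
F4 | step 3 | methyl (7S)-7-{[tert-butyl(dimethyl)silyl]oxy}-7-(4-methoxyphenyl)hept-2-ynoate | COc1ccc([C@@H](O[Si](C)(C)C(C)(C)C)CCCC#CC(=O)OC)cc1
F5 | step 1 | N-methoxy-N-methylhex-5-ynamide | C#CCCCC(=O)N(C)OC
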